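The route rests on an intramolecular Diels–Alder reaction of a furan. It exploits the 1,4-relationship in ring B between the ring-fusion carbon C5 and the oxygen-bearing C8: a 2-methylfuran supplies C5, C6, C7 and C8, and its oxygen becomes the C8 tertiary hydroxyl. A tethered (E)-3-methyl enoate supplies C9 and C10. One cycloaddition in a monocyclic precursor forms the C5–C10 and C8–C9 bonds, closes rings A and B and sets C5, C8, C9 and C10 under control of the C4 quaternary centre, made earlier by catalytic asymmetric allylation. In-flask reductive opening of the oxygen bridge, hydroboration, two B-alkyl Suzuki couplings and a vinylogous aldol reaction complete the target.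

Key step: step 6

Remark on numbering: labdane-type numbering is used. Ring A is C1–C5 and C10; ring B is C5–C10; the side chain is C11–C15; C18 is the carbon on the α face of C4 (the later carboxyl); C1′–C5′ are the butenolide atoms (C5′ is the ring CH). β is the face of the C10 methyl, α the opposite face.

Remark on assumptions: the enantiomers of TRIP (step 2) and BINOL (step 13) are assigned by analogy and would be confirmed on a test scale; the enantiomer that delivers the stated configuration is the one to use.

Step 1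
Reactants: 1 2-acetyl-5-methylfuran; 2 (methoxymethyl)triphenylphosphonium chloride
Product: 4 rac-2-(5-methylfuran-2-yl)propanal, via enol ether 3 (not isolated)
Conditions: KOtBu, THF, 0 °C → rt; then 1 M aq. HCl, THF, 0 °C
Reagents that add atoms: water (O)
Why: Wittig methoxymethylenation of the ketone and mild acid hydrolysis of the enol ether (one-carbon homologation) should give the α-branched aldehyde; its stereocentre is racemic and is reset in step 2.

Step 2
Reactants: 4 rac-2-(5-methylfuran-2-yl)propanal; 5 allyl alcohol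
Product: 6 (2R)-2-methyl-2-(5-methylfuran-2-yl)pent-4-enal
Conditions: Pd(PPh3)4 (3 mol %), (S)-TRIP (3 mol %), Ph2CHNH2 (40 mol %), 5 Å MS, toluene, 40 °C; then 2 M aq. HCl
Reagents that add atoms: none
Why: Catalytic asymmetric α-allylation of an α-branched aldehyde (amine, palladium and chiral phosphoric acid acting together): the enamine attacks a π-allylpalladium cation paired with the chiral phosphate, which should set the quaternary C4 as R.

Step 3
Reactants: 6 (2R)-2-methyl-2-(5-methylfuran-2-yl)pent-4-enal; 7 propane-1,3-dithiol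
Product: 8 2-[(2R)-2-(5-methylfuran-2-yl)pent-4-en-2-yl]-1,3-dithiane
Conditions: BF3·OEt2 (0.2 equiv), CH2Cl2, −20 → 0 °C
Reagents that add atoms: none
Why: Lewis acid catalysed dithioacetalisation of a non-enolisable aldehyde masks C18 as a bulky, robust formyl equivalent and leaves C4 untouched.

Step 4
Reactants: 9 methyl acetoacetate
Product: 10 methyl (2E)-3-{[(trifluoromethyl)sulfonyl]oxy}but-2-enoate
Conditions: Tf2O, 25% aq. Me4NOH, hexane, 5 °C → rt
Reagents that add atoms: trifluoromethanesulfonic anhydride (O=S(=O)(OS(=O)(=O)C(F)(F)F)C(F)(F)F)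
Why: Stereoselective enol triflation: the non-chelated tetramethylammonium enolate adopts the extended geometry, so O-sulfonylation should give the (E)-enol triflate.

Step 5
Reactants: 8 2-[(2R)-2-(5-methylfuran-2-yl)pent-4-en-2-yl]-1,3-dithiane; 10 methyl (2E)-3-{[(trifluoromethyl)sulfonyl]oxy}but-2-enoate
Product: 12 methyl (2E,7R)-7-(1,3-dithian-2-yl)-3-methyl-7-(5-methylfuran-2-yl)oct-2-enoate, via alkylborane 11 (not isolated)
Conditions: 9-BBN, THF, 0 °C → rt; then 10, Pd(dppf)Cl2 (5 mol %), AsPh3, 3 M aq. K3PO4, DMF, rt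
Reagents that add atoms: none
Why: Anti-Markovnikov hydroboration of the terminal alkene and B-alkyl Suzuki–Miyaura coupling, which proceeds with retention of the triflate geometry, should give the (E)-3-methyl enoate with the tether trans to the ester.

Step 6
Reactants: 12 methyl (2E,7R)-7-(1,3-dithian-2-yl)-3-methyl-7-(5-methylfuran-2-yl)oct-2-enoate
Product: 14 Δ5-octalin hydroxy ester, via oxa-bridged cycloadduct 13 (not isolated)
Conditions: MeAlCl2 (3 equiv), CH2Cl2, −78 → −30 °C; then Et3SiH (5 equiv), −78 → −30 °C; aq. NaHCO3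
Reagents that add atoms: none
Why: MeAlCl2 binds the ester and lowers the LUMO of the (E)-enoate so that the electron-rich 2,5-dialkylfuran (C5=C6–C7=C8) adds across C9=C10 in a concerted but asynchronous [4+2] cycloaddition (C5–C10 ahead of C8–C9), the closest precedent being the MeAlCl2-promoted intramolecular Diels–Alder reaction of furans with tethered enones. Ring A closes through the tether C4–C3–C2–C1 in a chair-like, tether-exo transition state by the C5–C10 bond, and ring B closes as the six-membered carbocycle of the 7-oxanorbornene by the C5–C10 and C8–C9 bonds. Suprafacial addition to the (E)-alkene places the C10 methyl and the C9 ester cis (both endo, β), the bridging oxygen fixes C5 and C8 on the α face, and the sense of addition relative to C4 follows from the 1,3-dithian-2-yl group taking the pseudo-equatorial site anti to the forming C5–C10 bond while the smaller methyl sits pseudo-axial. The step therefore needs facial selectivity with respect to C4 and the tether-exo mode, which the size difference of the two C4 substituents and the short tether should secure, while the regiochemistry is fixed by the tether. Because such furan adducts revert easily, the aluminium-bound adduct is reduced in the same flask: excess MeAlCl2 ionises the more strained C5–O bond (ionisation at C8 is disfavoured by the adjacent complexed ester, which is then also too electron-poor to act as a neighbouring group) and Et3SiH delivers hydride to C7 of the allyl cation in a Kursanov–Parnes type ionic hydrogenation. This should give the C5=C6 alkene and the free 8α-hydroxyl with C8, C9 and C10 untouched.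

Step 7
Reactants: 14 Δ5-octalin hydroxy ester
Product: 16 trans-decalin diol ester, via C6 alkylborane 15 (not isolated)
Conditions: BH3·THF (5 equiv), THF, 0 °C → rt; then NaBO3·4H2O, THF/H2O, rt
Reagents that add atoms: sodium perborate ([Na+].[Na+].O[B-]1(O)OO[B-](O)(O)OO1)
Why: Hydroboration–oxidation: BH3 adds syn from the α face, since the β face is screened by the axial methyls on C4, C8 and C10, with boron on the less substituted C6, so oxidation with retention should give 5α-H (trans ring fusion) and the equatorial 6α-OH.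

Step 8
Reactants: 16 trans-decalin diol ester
Product: 18 9β-vinyl decalin diol, via aldehyde 17 (not isolated)
Conditions: i-Bu2AlH (3.5 equiv), toluene, −78 °C; then Ph3P=CH2 (from Ph3PCH3Br, KN(SiMe3)2), THF, −78 °C → rt
Reagents that add atoms: methyltriphenylphosphonium bromide (C[P+](c1ccccc1)(c1ccccc1)c1ccccc1.[Br-])
Why: One-pot partial reduction of the ester to its aluminium hemiacetal and Wittig methylenation of the aldehyde released on warming should give the vinyl group; no stereocentre is formed and C9 keeps its equatorial β substituent.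

Step 9
Reactants: 18 9β-vinyl decalin diol; 10 methyl (2E)-3-{[(trifluoromethyl)sulfonyl]oxy}but-2-enoate
Product: 20 side-chain (E)-enoate, via alkylborane 19 (not isolated)
Conditions: 9-BBN (4 equiv), THF, rt → 40 °C; then 10, Pd(dppf)Cl2 (5 mol %), AsPh3, 3 M aq. K3PO4, DMF, rt
Reagents that add atoms: none
Why: Hydroboration of the only alkene places boron on C12, and B-alkyl Suzuki–Miyaura coupling with retention of the triflate geometry should form the C12–C13 bond and the (13E)-trisubstituted alkene.

Step 10
Reactants: 20 side-chain (E)-enoate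
Product: 21 (E)-allylic alcohol
Conditions: i-Bu2AlH (5 equiv), CH2Cl2, −78 → −20 °C
Reagents that add atoms: none
Why: 1,2-Reduction of the α,β-unsaturated ester by i-Bu2AlH should give the primary allylic alcohol without touching the alkene geometry.

Step 11
Reactants: 21 (E)-allylic alcohol
Product: 22 (E)-enal
Conditions: MnO2 (20 equiv), CH2Cl2, rt
Reagents that add atoms: none
Why: MnO2 oxidises only the allylic alcohol, so the secondary 6-OH, the tertiary 8-OH and the dithiane should survive.

Step 12
Reactants: 23 4-methylfuran-2(5H)-one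
Product: 24 trimethyl[(4-methylfuran-2-yl)oxy]silane
Conditions: Me3SiOTf, Et3N, CH2Cl2, 0 °C
Reagents that add atoms: trimethylsilyl trifluoromethanesulfonate (C[Si](C)(C)OS(=O)(=O)C(F)(F)F)
Why: Soft enolisation and O-silylation of the butenolide should give the aromatic 2-silyloxyfuran (silyl dienol ether).

Step 13
Reactants: 22 (E)-enal; 24 trimethyl[(4-methylfuran-2-yl)oxy]silane
Product: 26 dithiane triol bearing the butenolide, via silylated aldol adduct 25 (not isolated)
Conditions: Ti(OiPr)4 (20 mol %), (R)-BINOL (20 mol %), Et2O, −20 °C; then 1 M aq. HCl, THF, 0 °C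
Reagents that add atoms: none
Why: Vinylogous Mukaiyama aldol reaction: the Ti–BINOL Lewis acid activates the enal and the silyloxyfuran attacks through C5′ in an open transition state that should favour the syn (threo) pair C15/C5′, while the catalyst, not the remote decalin, selects the aldehyde face and so should set 15S and 5′S; the acid work-up cleaves the silyl ether.

Step 14
Reactants: 26 dithiane triol bearing the butenolide
Product: 27 C18 aldehyde
Conditions: PhI(OCOCF3)2 (1.5 equiv), NaHCO3, MeCN/H2O 9:1, 0 °C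
Reagents that add atoms: water (O)
Why: Oxidative hydrolysis of the dithioacetal by the hypervalent iodine reagent is fast at 0 °C and should unmask the neopentyl aldehyde without touching the alkenes, the alcohols or the butenolide.

Step 15
Reactants: 27 C18 aldehyde
Product: 28 CNP0292216.1
Conditions: NaClO2, NaH2PO4, 2-methyl-2-butene, t-BuOH/H2O, 0 °C → rt
Reagents that add atoms: sodium chlorite ([Na+].[O-]Cl=O)
Why: Pinnick oxidation converts only the aldehyde into the carboxylic acid under buffered conditions, with the alkene scavenger protecting the C13=C14 alkene and the allylic alcohol.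

Compound list
1 | 2-acetyl-5-methylfuran | CC(=O)c1ccc(C)o1 | starting material
2 | (methoxymethyl)triphenylphosphonium chloride | COC[P+](c1ccccc1)(c1ccccc1)c1ccccc1.[Cl-] | starting material
3 | 2-(1-methoxyprop-1-en-2-yl)-5-methylfuran (E/Z mixture) | COC=C(C)c1ccc(C)o1 | intermediate
4 | rac-2-(5-methylfuran-2-yl)propanal | CC(C=O)c1ccc(C)o1 | intermediate
5 | allyl alcohol (prop-2-en-1-ol) | C=CCO | starting material
6 | (2R)-2-methyl-2-(5-methylfuran-2-yl)pent-4-enal | C=CC[C@@](C)(C=O)c1ccc(C)o1 | intermediate
7 | propane-1,3-dithiol | SCCCS | starting material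
8 | 2-[(2R)-2-(5-methylfuran-2-yl)pent-4-en-2-yl]-1,3-dithiane | C=CC[C@@](C)(C1SCCCS1)c1ccc(C)o1 | intermediate
9 | methyl acetoacetate (methyl 3-oxobutanoate) | COC(=O)CC(C)=O | starting material
10 | methyl (2E)-3-{[(trifluoromethyl)sulfonyl]oxy}but-2-enoate | COC(=O)/C=C(\C)OS(=O)(=O)C(F)(F)F | intermediate
11 | 9-[(4R)-4-(1,3-dithian-2-yl)-4-(5-methylfuran-2-yl)pentyl]-9-borabicyclo[3.3.1]nonane | B1(CCC[C@@](C)(C2SCCCS2)c2ccc(C)o2)C2CCCC1CCC2 | intermediate
12 | methyl (2E,7R)-7-(1,3-dithian-2-yl)-3-methyl-7-(5-methylfuran-2-yl)oct-2-enoate | COC(=O)/C=C(\C)CCC[C@@](C)(C1SCCCS1)c1ccc(C)o1 | intermediate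
13 | oxa-bridged cycloadduct: methyl 4α-(1,3-dithian-2-yl)-5α,8α-epoxy-4β,8β,10β-trimethyl-Δ6-octalin-9β-carboxylate (H9 α) | COC(=O)[C@@H]1[C@@]2(C)CCC[C@@](C)(C3SCCCS3)[C@@]42C=C[C@@]1(C)O4 | intermediate
14 | methyl 4α-(1,3-dithian-2-yl)-8α-hydroxy-4β,8β,10β-trimethyl-Δ5-octalin-9β-carboxylate | COC(=O)[C@@H]1[C@@]2(C)CCC[C@@](C)(C3SCCCS3)C2=CC[C@@]1(C)O | intermediate
15 | 6α-boryl derivative of 14 (5α-H, C6–BH2) | COC(=O)[C@@H]1[C@@]2(C)CCC[C@@](C)(C3SCCCS3)[C@@H]2[C@@H](B)C[C@@]1(C)O | intermediate
16 | methyl 4α-(1,3-dithian-2-yl)-6α,8α-dihydroxy-4β,8β,10β-trimethyl-5α-decalin-9β-carboxylate (trans-fused) | COC(=O)[C@@H]1[C@@]2(C)CCC[C@@](C)(C3SCCCS3)[C@@H]2[C@@H](O)C[C@@]1(C)O | intermediate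
17 | 9β-formyl analogue of 16 (C11 aldehyde, 6α,8α-diol) | O=C[C@@H]1[C@@]2(C)CCC[C@@](C)(C3SCCCS3)[C@@H]2[C@@H](O)C[C@@]1(C)O | intermediate
18 | 9β-vinyl analogue of 16 (C11=C12, 6α,8α-diol) | C=C[C@@H]1[C@@]2(C)CCC[C@@](C)(C3SCCCS3)[C@@H]2[C@@H](O)C[C@@]1(C)O | intermediate
19 | C12-(9-borabicyclo[3.3.1]nonan-9-yl) derivative of 18 | B1(CC[C@@H]2[C@@]3(C)CCC[C@@](C)(C4SCCCS4)[C@@H]3[C@@H](O)C[C@@]2(C)O)C2CCCC1CCC2 | intermediate
20 | methyl (13E)-enoate: 9β-[(3E)-5-methoxy-3-methyl-5-oxopent-3-en-1-yl] decalin 6α,8α-diol with 4α-(1,3-dithian-2-yl) | COC(=O)/C=C(\C)CC[C@@H]1[C@@]2(C)CCC[C@@](C)(C3SCCCS3)[C@@H]2[C@@H](O)C[C@@]1(C)O | intermediate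
21 | (13E)-allylic alcohol (C15–OH) corresponding to 20 | OC/C=C(\C)CC[C@@H]1[C@@]2(C)CCC[C@@](C)(C3SCCCS3)[C@@H]2[C@@H](O)C[C@@]1(C)O | intermediate
22 | (13E)-enal (C15 aldehyde) corresponding to 20 | O=C/C=C(\C)CC[C@@H]1[C@@]2(C)CCC[C@@](C)(C3SCCCS3)[C@@H]2[C@@H](O)C[C@@]1(C)O | intermediate
23 | 4-methylfuran-2(5H)-one | CC1=CC(=O)OC1 | starting material
24 | trimethyl[(4-methylfuran-2-yl)oxy]silane | Cc1coc(O[Si](C)(C)C)c1 | intermediate
25 | 15-O-trimethylsilyl ether of 26 (15S,5′S) | CC1=CC(=O)O[C@@H]1[C@@H](O[Si](C)(C)C)/C=C(\C)CC[C@@H]1[C@@]2(C)CCC[C@@](C)(C3SCCCS3)[C@@H]2[C@@H](O)C[C@@]1(C)O | intermediate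
26 | (15S,5′S)-6α,8α,15-triol with the 4-methylbutenolide on C15 and 4α-(1,3-dithian-2-yl) | CC1=CC(=O)O[C@@H]1[C@@H](O)/C=C(\C)CC[C@@H]1[C@@]2(C)CCC[C@@](C)(C3SCCCS3)[C@@H]2[C@@H](O)C[C@@]1(C)O | intermediate
27 | C18 aldehyde (4α-formyl) corresponding to 26 | CC1=CC(=O)O[C@@H]1[C@@H](O)/C=C(\C)CC[C@@H]1[C@@]2(C)CCC[C@@](C)(C=O)[C@@H]2[C@@H](O)C[C@@]1(C)O | intermediate
28 | CNP0292216.1 (4α-carboxylic acid; 4β,8β,10β-trimethyl; 5α-H; 6α,8α-diol; 9α-H; 13E; 15S; 5′S) | CC1=CC(=O)O[C@@H]1[C@@H](O)/C=C(\C)CC[C@@H]1[C@@]2(C)CCC[C@@](C)(C(=O)O)[C@@H]2[C@@H](O)C[C@@]1(C)O | target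

Total step count: 15
Longest linear sequence: 13 steps (steps 1, 2, 3, 5, 6, 7, 8, 9, 10, 11, 13, 14, 15)

Steps most likely to fail

Step 6. The β,β-disubstituted enoate may be too weak a dienophile for a cycloaddition that creates two adjacent quaternary carbons. The adduct may revert before it is reduced, and the two C4 substituents may discriminate poorly between the furan faces. The allyl cation may also be captured by chloride or rearrange instead of taking up hydride. The fallback separates the two events and uses a more electrophilic dienophile; it sets out from 12 and comes back at 13. Enoate 12 is reduced with i-Bu2AlH to the allylic alcohol F1 and oxidised with MnO2 to the enal F2. Cycloaddition of F2 with Me2AlCl in CH2Cl2 at −78 °C should give the bridged aldehyde F3, which is isolated cold. Pinnick oxidation (NaClO2, NaH2PO4, large excess of 2-methyl-2-butene) gives the acid F4, and Me3SiCHN2 in MeOH/toluene gives ester 13. Compound 13 is then treated with MeAlCl2 and Et3SiH as in the second stage of step 6 to reach 14.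

Step 13. Face selection at the β,β-disubstituted enal by the titanium catalyst may be low, and the syn/anti preference of the open transition state may be eroded, with no help from the remote stereocentres. The fallback replaces catalyst control by resolution; it sets out from 22 and comes back at 26. Enal 22 and silyloxyfuran 24 are combined with BF3·OEt2 in CH2Cl2 at −78 °C and worked up with aq. HCl. This should still favour the syn relationship but gives both syn adducts, 26 and its (15R,5′R)-diastereomer F5. Burkholderia cepacia lipase with vinyl acetate is then expected to acetylate the (15R)-carbinol to the acetate F6, so that unchanged 26 is separated as the alcohol.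

Step 8. The aluminium hemiacetal may be over-reduced to the primary alcohol. The β-oxygenated aldehyde set free in the basic ylide solution may fragment by retro-aldol cleavage of the C8–C9 bond or epimerise at C9. The fallback protects first and isolates the aldehyde; it sets out from 16 and comes back at 18. Both hydroxyls of 16 are silylated with Et3SiOTf and 2,6-lutidine to the bis(triethylsilyl) ether F7. i-Bu2AlH at −78 °C gives the isolated β-silyloxy aldehyde F8, and salt-free Ph3P=CH2 at −78 °C gives the vinyl compound F9. HF·pyridine in THF then returns diol 18.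

Further compounds
F1 | step 6 | (2E,7R)-7-(1,3-dithian-2-yl)-3-methyl-7-(5-methylfuran-2-yl)oct-2-en-1-ol | OC/C=C(\C)CCC[C@@](C)(C1SCCCS1)c1ccc(C)o1
F2 | step 6 | (2E,7R)-7-(1,3-dithian-2-yl)-3-methyl-7-(5-methylfuran-2-yl)oct-2-enal | O=C/C=C(\C)CCC[C@@](C)(C1SCCCS1)c1ccc(C)o1
F3 | step 6 | oxa-bridged cycloadduct aldehyde (9β-formyl analogue of 13) | O=C[C@@H]1[C@@]2(C)CCC[C@@](C)(C3SCCCS3)[C@@]42C=C[C@@]1(C)O4
F4 | step 6 | oxa-bridged cycloadduct acid (9β-carboxylic acid analogue of 13) | OC(=O)[C@@H]1[C@@]2(C)CCC[C@@](C)(C3SCCCS3)[C@@]42C=C[C@@]1(C)O4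
F5 | step 13 | (15R,5′R)-diastereomer of 26 | CC1=CC(=O)O[C@H]1[C@H](O)/C=C(\C)CC[C@@H]1[C@@]2(C)CCC[C@@](C)(C3SCCCS3)[C@@H]2[C@@H](O)C[C@@]1(C)O
F6 | step 13 | 15-O-acetate of F5 | CC1=CC(=O)O[C@H]1[C@H](OC(C)=O)/C=C(\C)CC[C@@H]1[C@@]2(C)CCC[C@@](C)(C3SCCCS3)[C@@H]2[C@@H](O)C[C@@]1(C)O
F7 | step 8 | 6α,8α-bis(triethylsilyl) ether of 16 | COC(=O)[C@@H]1[C@@]2(C)CCC[C@@](C)(C3SCCCS3)[C@@H]2[C@@H](O[Si](CC)(CC)CC)C[C@@]1(C)O[Si](CC)(CC)CC
F8 | step 8 | 6α,8α-bis(triethylsilyl) ether of aldehyde 17 | O=C[C@@H]1[C@@]2(C)CCC[C@@](C)(C3SCCCS3)[C@@H]2[C@@H](O[Si](CC)(CC)CC)C[C@@]1(C)O[Si](CC)(CC)CC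
F9 | step 8 | 6α,8α-bis(triethylsilyl) ether of 18 | C=C[C@@H]1[C@@]2(C)CCC[C@@](C)(C3SCCCS3)[C@@H]2[C@@H](O[Si](CC)(CC)CC)C[C@@]1(C)O[Si](CC)(CC)CC
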